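**Plan** (target numbering: C1 = CH–OTig next to =CH, C2 = =CH, C3 = =C–C7H2OH, C4 = CH–OTig, C5 = CH–OAc, C6 = CH–iPr)

1. Retrosynthesis: the C7 silyl ether and the three esters come off first and C1 is raised to a ketone. The resulting cyclohex-2-enone is cut at C1–C2 and C3–C4 in one stroke into a propargyl ether (C2, C3, C7) and a cyclobutanone (C1, C6, C5, C4, held by a temporary C1–C4 bond). The cyclobutanone is cut by [2+2] into an isopropylketene equivalent (C1, C6) and 2,2-dimethyl-1,3-dioxole (C4, C5).
2. Enabling feature: C1 and C4 flank the C2=C3 double bond and are bridged on the other side by only C6–C5, so the six-membered ring equals a four-membered C1–C6–C5–C4 ring plus an alkyne. The cis C4/C5 oxygens can be tied in a dioxolane fused to that ring (2,4-dioxabicyclo[3.2.0]heptan-6-one), and its strain drives the event.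
3. Forward order of rings: dioxole, then cyclobutanone, then ring expansion to the cyclohexenone by nickel-catalysed alkyne insertion. After that the dioxolane is opened, C1 is reduced and the oxygens are acylated one kind at a time.
4. Stereochemistry: C4/C5 are cis from the dioxole and absolute from a C2-symmetric pyrrolidine auxiliary on the keteniminium salt. C6 is set by equilibration (trans to C5–O), and C4 passes through the key step with retention. C1 is set by hydride delivery from the C5 hydroxyl (1,3-anti).

Key step: step 6

Auxiliary: the enantiomer used is the one that leads to the (4S,5R) series of the target. The sense of induction is checked on the first run, and the two enantiomers of the amine are equally available.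
Remark: all Why lines use the target numbering given above.

**Step 1**
Reactants: 1 2,2-dimethyl-1,3-dioxolane-4-carboxylic acid (racemate or either enantiomer)
Product: 2 2,2-dimethyl-1,3-dioxolan-4-yl acetate
Conditions: Pb(OAc)4, pyridine, MeCN, rt
Reagents that add atoms: lead(IV) acetate, CC(=O)O[Pb](OC(C)=O)(OC(C)=O)OC(C)=O
Why: Kochi-type oxidative decarboxylation, in which the α-alkoxy radical/oxocarbenium ion left after loss of CO2 is captured by acetate as in the standard preparation of 4-acetoxy-1,3-dioxolanes; the stereocentre does not matter because step 2 removes it.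

**Step 2**
Reactants: 2 2,2-dimethyl-1,3-dioxolan-4-yl acetate
Product: 3 2,2-dimethyl-1,3-dioxole
Conditions: flash vacuum pyrolysis, 450 °C, 0.1 mbar; trap at −78 °C over Et3N; distillation
Reagents that add atoms: none
Why: Ester pyrolysis (thermal syn-elimination through a six-membered transition state) of the activated acylal-type acetate should give the cyclic enediol ether, and base in the trap protects the acid-sensitive product.

**Step 3**
Reactants: 4 3-methylbutanoyl chloride (isovaleryl chloride); 5 trans-2,5-dimethylpyrrolidine (enantiomer matched to the required configuration of 10)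
Product: 6 1-(trans-2,5-dimethylpyrrolidin-1-yl)-3-methylbutan-1-one
Conditions: Et3N, CH2Cl2, 0 °C to rt
Reagents that add atoms: none
Why: Schotten–Baumann-type N-acylation; both stereocentres come unchanged from the commercial amine.

**Step 4**
Reactants: 6 1-(trans-2,5-dimethylpyrrolidin-1-yl)-3-methylbutan-1-one; 3 2,2-dimethyl-1,3-dioxole
Product: 10 (1R,5R,7R)-7-isopropyl-3,3-dimethyl-2,4-dioxabicyclo[3.2.0]heptan-6-one (isopropyl exo, trans to the dioxolane oxygens), via keteniminium triflate 7 (not isolated), via cyclobutaniminium triflate 8 (not isolated), via endo-isopropyl ketone 9 (not isolated)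
Conditions: Tf2O, 2,4,6-collidine, CH2Cl2, −20 °C to reflux; aq. NaHCO3, rt; DBU (cat.), CH2Cl2, rt
Reagents that add atoms: water, O
Why: Auxiliary-controlled keteniminium–olefin [2+2] cycloaddition, in which the electron-rich dioxole attacks the central carbon of the heterocumulene from the side of its hydrogen and on the face left open by the C2-symmetric pyrrolidine, so that C4 and C5 are set (cis by the ring of 3, absolute by the auxiliary), hydrolysis frees ketone and auxiliary, and DBU equilibrates C6 to the less hindered epimer trans to C5–O.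

**Step 5**
Reactants: 11 prop-2-yn-1-ol
Product: 12 tert-butyl(diphenyl)(prop-2-yn-1-yloxy)silane
Conditions: TBDPSCl, imidazole, DMF, rt
Reagents that add atoms: tert-butyl(chloro)diphenylsilane, CC(C)(C)[Si](Cl)(c1ccccc1)c1ccccc1
Why: Standard silylation of a primary alcohol; the bulky group also serves regiocontrol and slows alkyne oligomerisation in step 6.

**Step 6**
Reactants: 10 (1R,5R,7R)-7-isopropyl-3,3-dimethyl-2,4-dioxabicyclo[3.2.0]heptan-6-one; 12 tert-butyl(diphenyl)(prop-2-yn-1-yloxy)silane
Product: 13 (3aR,4R,7aS)-7-{[tert-butyl(diphenyl)silyl]oxymethyl}-4-isopropyl-2,2-dimethyl-3a,7a-dihydro-1,3-benzodioxol-5(4H)-one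
Conditions: Ni(cod)2 (10 mol %), IMes (10 mol %), toluene, 80 °C, 12 added slowly by syringe pump
Reagents that add atoms: none
Why: Proposed new method: Ni(0) binds the strained ketone of 10 and the alkyne and couples them oxidatively to a spiro oxanickelacyclopentene in which the CH terminus of 12 is bonded to the carbonyl carbon (C1–C2) and nickel sits on C3, β-carbon elimination then shifts the acetal-bearing ring carbon C4 from C1 to nickel with release of the cyclobutane strain, and C(sp2)–C(sp3) reductive elimination from the seven-membered nickelacycle forms C3–C4 and returns Ni(0). The closest known reaction type is the Ni(0)-catalysed intermolecular insertion of internal alkynes into the acyl–carbon bond of cyclobutanones, 3-oxetanones and 3-azetidinones (formal [4+2]); new are the terminal alkyne and a cyclobutanone substituted at both α-carbons. The six-membered ring is closed by two-carbon ring expansion of the four-membered ring, the last event being reductive elimination within a metallacycle, so that no exo/endo mode applies and the cis geometry of C2=C3 in the ring follows from the syn relation of C1 and nickel in the first metallacycle. No new stereocentre arises: C4 moves to nickel and on to C3 with retention in two concerted steps, C5 is a spectator, and C6 stays in its thermodynamically preferred configuration next to the ketone. The step needs cleavage of C1–C4 and not C1–C6, which the substrate secures because C4 is less hindered than the isopropyl-bearing C6, gives an inductively stabilised α-alkoxyalkyl–nickel bond as in the oxetanone case and can guide nickel through its acetal oxygen; it needs H at C2 and CH2OSi at C3, which follows from bond formation between the crowded ketone carbon and the unsubstituted alkyne carbon as in Ni–NHC couplings of terminal alkynes with aldehydes; and it needs the cross-reaction to outrun alkyne oligomerisation, which slow addition, the bulky silyl ether and the NHC ligand serve. β-Alkoxide elimination from the alkylnickel intermediate is held back because the dioxolane ring keeps the Ni–C4–C5–O dihedral angle far from syn-periplanar.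

**Step 7**
Reactants: 13 (3aR,4R,7aS)-7-{[tert-butyl(diphenyl)silyl]oxymethyl}-4-isopropyl-2,2-dimethyl-3a,7a-dihydro-1,3-benzodioxol-5(4H)-one
Product: 14 (4S,5R,6R)-3-{[tert-butyl(diphenyl)silyl]oxymethyl}-4,5-dihydroxy-6-isopropylcyclohex-2-en-1-one
Conditions: AcOH/H2O (4:1), 40 °C
Reagents that add atoms: none
Why: Acid-catalysed acetal hydrolysis that a TBDPS ether survives; the mildly acidic medium avoids base-induced β-elimination of the C5 oxygen, and no stereocentre is touched.

**Step 8**
Reactants: 14 (4S,5R,6R)-3-{[tert-butyl(diphenyl)silyl]oxymethyl}-4,5-dihydroxy-6-isopropylcyclohex-2-en-1-one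
Product: 15 (1S,4S,5R,6S)-3-{[tert-butyl(diphenyl)silyl]oxymethyl}-6-isopropylcyclohex-2-ene-1,4,5-triol
Conditions: Me4NBH(OAc)3, MeCN/AcOH (1:1), −30 to 0 °C
Reagents that add atoms: none
Why: Evans–Saksena reduction, in which the C5 hydroxyl exchanges onto boron and delivers hydride within the molecule to the ketone face syn to C5–O, so that the new C1 carbinol is 1,3-anti to C5–OH and cis to the isopropyl group, while the reagent leaves a non-directed enone alone.

**Step 9**
Reactants: 15 (1S,4S,5R,6S)-3-{[tert-butyl(diphenyl)silyl]oxymethyl}-6-isopropylcyclohex-2-ene-1,4,5-triol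
Product: 16 (1R,2S,5S,6S)-3-{[tert-butyl(diphenyl)silyl]oxymethyl}-2,5-dihydroxy-6-isopropylcyclohex-3-en-1-yl acetate (acetate at C5 of the target)
Conditions: AcCl (1.1 equiv), i-Pr2NEt, 2-aminoethyl diphenylborinate (10 mol %), MeCN, rt
Reagents that add atoms: acetyl chloride, CC(=O)Cl
Why: Borinic-acid-catalysed regioselective monoacylation of a cis-1,2-diol, in which the catalyst binds only the cis C4/C5 pair and activates its equatorial oxygen (C5), while the pseudoaxial allylic hydroxyls at C4 and C1 stay free.

**Step 10**
Reactants: 16 (1R,2S,5S,6S)-3-{[tert-butyl(diphenyl)silyl]oxymethyl}-2,5-dihydroxy-6-isopropylcyclohex-3-en-1-yl acetate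
Product: 17 (1S,4S,5R,6S)-5-acetoxy-3-{[tert-butyl(diphenyl)silyl]oxymethyl}-6-isopropylcyclohex-2-ene-1,4-diyl bis[(E)-2-methylbut-2-enoate]
Conditions: tigloyl chloride (excess), pyridine, DMAP (cat.), CH2Cl2, 0 to 40 °C
Reagents that add atoms: (E)-2-methylbut-2-enoyl chloride (tigloyl chloride), C/C=C(\C)C(=O)Cl
Why: DMAP-catalysed esterification of both remaining secondary alcohols in one step; pyridine instead of a trialkylamine avoids vinylketene formation and deconjugation, and the (E)-ester is the stable isomer.

**Step 11**
Reactants: 17 (1S,4S,5R,6S)-5-acetoxy-3-{[tert-butyl(diphenyl)silyl]oxymethyl}-6-isopropylcyclohex-2-ene-1,4-diyl bis[(E)-2-methylbut-2-enoate]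
Product: 18 (1S,4S,5R,6S)-5-acetoxy-3-(hydroxymethyl)-6-isopropylcyclohex-2-ene-1,4-diyl bis[(E)-2-methylbut-2-enoate] (target)
Conditions: HF·pyridine, pyridine/THF, 0 °C to rt
Reagents that add atoms: none
Why: Fluoride-mediated desilylation under weakly acidic conditions, which spare the three esters and suppress acyl migration from C4–O to the freed C7 hydroxyl.

**Compound list**
1 | 2,2-dimethyl-1,3-dioxolane-4-carboxylic acid | CC1(C)OCC(O1)C(=O)O | starting material
2 | 2,2-dimethyl-1,3-dioxolan-4-yl acetate | CC(=O)OC1COC(C)(C)O1 | intermediate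
3 | 2,2-dimethyl-1,3-dioxole | CC1(C)OC=CO1 | intermediate
4 | 3-methylbutanoyl chloride | CC(C)CC(=O)Cl | starting material
5 | trans-2,5-dimethylpyrrolidine (one enantiomer; the auxiliary is drawn without stereodescriptors throughout 5–8) | CC1CCC(C)N1 | starting material
6 | 1-(trans-2,5-dimethylpyrrolidin-1-yl)-3-methylbutan-1-one | CC(C)CC(=O)N1C(C)CCC1C | intermediate
7 | trans-2,5-dimethyl-1-(3-methylbut-1-en-1-ylidene)pyrrolidinium triflate (keteniminium triflate) | CC(C)C=C=[N+]1C(C)CCC1C.[O-]S(=O)(=O)C(F)(F)F | intermediate
8 | cyclobutaniminium triflate (trans-2,5-dimethylpyrrolidinium form of ketone 9) | CC3CCC(C)[N+]3=C1[C@@H]2OC(C)(C)O[C@@H]2[C@@H]1C(C)C.[O-]S(=O)(=O)C(F)(F)F | intermediate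
9 | (1R,5R,7S)-7-isopropyl-3,3-dimethyl-2,4-dioxabicyclo[3.2.0]heptan-6-one (isopropyl endo) | O=C1[C@@H]2OC(C)(C)O[C@@H]2[C@@H]1C(C)C | intermediate
10 | (1R,5R,7R)-7-isopropyl-3,3-dimethyl-2,4-dioxabicyclo[3.2.0]heptan-6-one (isopropyl exo) | O=C1[C@@H]2OC(C)(C)O[C@@H]2[C@H]1C(C)C | intermediate
11 | prop-2-yn-1-ol | C#CCO | starting material
12 | tert-butyl(diphenyl)(prop-2-yn-1-yloxy)silane | C#CCO[Si](c1ccccc1)(c1ccccc1)C(C)(C)C | intermediate
13 | (3aR,4R,7aS)-7-{[tert-butyl(diphenyl)silyl]oxymethyl}-4-isopropyl-2,2-dimethyl-3a,7a-dihydro-1,3-benzodioxol-5(4H)-one | O=C1C=C(CO[Si](c3ccccc3)(c4ccccc4)C(C)(C)C)[C@@H]2OC(C)(C)O[C@@H]2[C@H]1C(C)C | intermediate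
14 | (4S,5R,6R)-3-{[tert-butyl(diphenyl)silyl]oxymethyl}-4,5-dihydroxy-6-isopropylcyclohex-2-en-1-one | O=C1C=C(CO[Si](c2ccccc2)(c2ccccc2)C(C)(C)C)[C@H](O)[C@H](O)[C@H]1C(C)C | intermediate
15 | (1S,4S,5R,6S)-3-{[tert-butyl(diphenyl)silyl]oxymethyl}-6-isopropylcyclohex-2-ene-1,4,5-triol | O[C@H]1C=C(CO[Si](c2ccccc2)(c2ccccc2)C(C)(C)C)[C@H](O)[C@H](O)[C@H]1C(C)C | intermediate
16 | (1R,2S,5S,6S)-3-{[tert-butyl(diphenyl)silyl]oxymethyl}-2,5-dihydroxy-6-isopropylcyclohex-3-en-1-yl acetate | O[C@H]1C=C(CO[Si](c2ccccc2)(c2ccccc2)C(C)(C)C)[C@H](O)[C@H](OC(C)=O)[C@H]1C(C)C | intermediate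
17 | (1S,4S,5R,6S)-5-acetoxy-3-{[tert-butyl(diphenyl)silyl]oxymethyl}-6-isopropylcyclohex-2-ene-1,4-diyl bis[(E)-2-methylbut-2-enoate] | C/C=C(\C)C(=O)O[C@H]1C=C(CO[Si](c2ccccc2)(c2ccccc2)C(C)(C)C)[C@H](OC(=O)/C(C)=C/C)[C@H](OC(C)=O)[C@H]1C(C)C | intermediate
18 | (1S,4S,5R,6S)-5-acetoxy-3-(hydroxymethyl)-6-isopropylcyclohex-2-ene-1,4-diyl bis[(E)-2-methylbut-2-enoate] | C/C=C(\C)C(=O)O[C@H]1C=C(CO)[C@H](OC(=O)/C(C)=C/C)[C@H](OC(C)=O)[C@H]1C(C)C | target

**Step count**
Total step count: 11. Longest linear sequence: 9 (steps 1, 2, 4, 6, 7, 8, 9, 10, 11).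

**Steps most likely to fail**

**1. Step 6 (Proposed new method).**
- Risk: oligomerisation of the terminal alkyne at nickel may outrun oxidative coupling with the hindered ketone. The alkylnickel intermediate may also be lost through β-hydride elimination.
- Fallback, from 10 and 12 back to 13: the two bonds are made one after the other by established reaction types. The lithium acetylide of 12 (n-BuLi, THF, −78 °C) is added to 10 to give the tertiary propargylic cyclobutanol F1 (C1–C2 bond; the configuration at the carbinol carbon is of no consequence).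
- Hydroxyl-directed trans-hydroalumination with Red-Al followed by an iodine quench gives the (Z)-γ-iodoallylic cyclobutanol F2, with iodine on C3 cis to the carbinol carbon.
- Pd(OAc)2, phosphine ligand and Cs2CO3 in toluene at 80 °C then effect the intramolecular ring-opening coupling of a tert-cyclobutanol with a tethered C(sp2)–halide. The sequence is oxidative addition, palladium alkoxide, β-carbon elimination and reductive elimination, as established for 1-(2-haloaryl)cyclobutanols. This closes C3–C4 and gives 13.

**2. Step 4.**
- Risk: cationic polymerisation of the dioxole in the triflate medium, or poor facial selectivity of the auxiliary.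
- Fallback, from 4 and 3 back to 10: 4 is dehydrochlorinated with Et3N in refluxing ether in the presence of excess 3. The isopropylketene F3 formed in the flask is trapped in a thermal ketene–enol ether [2+2] cycloaddition.
- DBU equilibration gives the racemic exo ketone, that is 10 together with the mirror-image ketone F4. The two are separated by preparative chromatography on a chiral stationary phase.

**3. Step 8.**
- Risk: slow internal hydride delivery, because the ring must reach a conformer with an axial C5–O bond. Competing external attack would erode the facial selectivity at C1.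
- Fallback, from 13 back to 17: Luche reduction of 13 (NaBH4, CeCl3, MeOH, −78 °C) sends hydride to the face opposite the dioxolane. It gives the C1-epimeric allylic alcohol F5 (hydroxyl trans to isopropyl).
- Mitsunobu reaction with tiglic acid (PPh3, DIAD, toluene) inverts C1 and installs the first ester, giving the C1 tiglate acetonide F6.
- Aqueous acetic acid then gives the C4,C5-diol F7, and borinic-acid-catalysed acetylation gives the C5 acetate F8. Tigloyl chloride, pyridine and DMAP acylate C4–OH to give 17.

**Further compounds**
F1 | step 6 | tertiary propargylic cyclobutanol (adduct of lithiated 12 to 10) | OC1(C#CCO[Si](c3ccccc3)(c4ccccc4)C(C)(C)C)[C@@H]2OC(C)(C)O[C@@H]2[C@H]1C(C)C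
F2 | step 6 | (Z)-γ-iodoallylic cyclobutanol | OC1(/C=C(\I)CO[Si](c3ccccc3)(c4ccccc4)C(C)(C)C)[C@@H]2OC(C)(C)O[C@@H]2[C@H]1C(C)C
F3 | step 4 | isopropylketene (3-methylbut-1-en-1-one) | CC(C)C=C=O
F4 | step 4 | (1S,5S,7S)-7-isopropyl-3,3-dimethyl-2,4-dioxabicyclo[3.2.0]heptan-6-one (mirror image of 10) | O=C1[C@H]2OC(C)(C)O[C@H]2[C@@H]1C(C)C
F5 | step 8 | C1-epimeric allylic alcohol (acetonide, hydroxyl trans to isopropyl) | O[C@@H]1C=C(CO[Si](c3ccccc3)(c4ccccc4)C(C)(C)C)[C@@H]2OC(C)(C)O[C@@H]2[C@H]1C(C)C
F6 | step 8 | C1 tiglate acetonide | C/C=C(\C)C(=O)O[C@H]1C=C(CO[Si](c3ccccc3)(c4ccccc4)C(C)(C)C)[C@@H]2OC(C)(C)O[C@@H]2[C@H]1C(C)C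
F7 | step 8 | C1 tiglate C4,C5-diol | C/C=C(\C)C(=O)O[C@H]1C=C(CO[Si](c2ccccc2)(c2ccccc2)C(C)(C)C)[C@H](O)[C@H](O)[C@H]1C(C)C
F8 | step 8 | C1 tiglate C5 acetate with free C4 hydroxyl | C/C=C(\C)C(=O)O[C@H]1C=C(CO[Si](c2ccccc2)(c2ccccc2)C(C)(C)C)[C@H](O)[C@H](OC(C)=O)[C@H]1C(C)C
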